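**Assumptions:** (Z)-oct-2-en-1-ol, (R)-4-(tert-butyldimethylsilyloxy)cyclopent-2-en-1-one and methyl 7-hydroxyhept-5-ynoate are taken as catalogue compounds. Prostanoid numbering (C1 ester to C20) is used for positions. The route is a design from known reaction types and has not been run.

## Retrosynthetic overview

1. C7–OAc: chemoselective acetylation of the secondary aldol hydroxyl (tertiary C12–OH left free).
2. C7–C8: anti-aldol of the alkoxide/α′-enolate dianion of (S)-4-hydroxy-2-iodo-4-[(Z)-oct-2-enyl]cyclopent-2-enone with methyl (Z)-7-oxohept-5-enoate; this sets C7 and C8.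
3. C10–I: α-iodination of the hydroxy-enone.
4. C12: 1,2-addition of a (Z)-oct-2-enyl barium reagent to (R)-4-TBSO-cyclopentenone anti to OTBS, then desilylation and allylic oxidation (carbonyl transposition).
5. No ring is formed: the single cyclopentene ring is purchased intact. The Z-enal comes from an alkynol by Lindlar reduction and oxidation.

## Route

**Step 1**
Reactants: 1, (Z)-oct-2-en-1-ol
Product: 2, (Z)-1-chlorooct-2-ene
Conditions: MsCl, LiCl, 2,4,6-collidine, DMF, 0 °C
Reagents that add atoms: lithium chloride, [Li+].[Cl-] (chloride source; MsCl only activates the alcohol)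
Why: Collington–Meyers mesylation and in-situ SN2 chloride displacement converts a primary allylic alcohol to the chloride without SN2′ transposition or Z→E isomerisation.

**Step 2**
Reactants: 2, (Z)-1-chlorooct-2-ene; 3, (R)-4-(tert-butyldimethylsilyloxy)cyclopent-2-en-1-one
Product: 4, (1S,4R)-4-(tert-butyldimethylsilyloxy)-1-[(Z)-oct-2-en-1-yl]cyclopent-2-en-1-ol (OH cis to OTBS)
Conditions: Rieke Ba (BaI2 + 2 Li biphenylide, THF, rt); 2, −78 °C; then 3, −78 °C; sat. NH4Cl; chromatographic removal of the minor diastereomer
Reagents that add atoms: none (both partners are numbered reactants)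
Why: Yamamoto allylbarium carbonyl allylation is α-selective, retains the Z geometry at −78 °C and adds 1,2 to the enone; attack anti to the C4 OTBS group sets the future C12. The minor syn adduct must be removed here because it gives the enantiomer after step 4.

**Step 3**
Reactants: 4
Product: 5, (1S,4R)-1-[(Z)-oct-2-en-1-yl]cyclopent-2-ene-1,4-diol (cis-diol)
Conditions: TBAF, THF, 0 °C → rt
Reagents that add atoms: none
Why: Fluoride-mediated desilylation frees the secondary allylic alcohol without touching the tertiary carbinol stereocentre.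

**Step 4**
Reactants: 5
Product: 6, (S)-4-hydroxy-4-[(Z)-oct-2-en-1-yl]cyclopent-2-en-1-one
Conditions: activated MnO2 (excess), CH2Cl2, rt
Reagents that add atoms: none
Why: MnO2 allylic oxidation takes only the secondary allylic alcohol (the tertiary one cannot oxidise, and no Cr(VI) means no Babler–Dauben transposition). This completes a 1,3-carbonyl transposition that leaves C12 as the only stereocentre.

**Step 5**
Reactants: 6
Product: 7, (S)-4-hydroxy-2-iodo-4-[(Z)-oct-2-en-1-yl]cyclopent-2-en-1-one
Conditions: I2 (1.5 equiv), pyridine/CH2Cl2 1:1, 0 °C → rt, dark; aq. Na2S2O3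
Reagents that add atoms: iodine, II
Why: Johnson α-iodination (pyridine conjugate addition, enolate iodination, E1cB loss of pyridine) places iodine at the enone α-carbon (C10); pyridine-complexed I2 is a weak electrophile toward the isolated Z-alkene.

**Step 6**
Reactants: 8, methyl 7-hydroxyhept-5-ynoate
Product: 9, methyl (Z)-7-hydroxyhept-5-enoate
Conditions: H2 (1 atm), Lindlar catalyst, quinoline, EtOAc, rt
Reagents that add atoms: none
Why: Lindlar semihydrogenation delivers H2 syn to the alkyne and gives the Z-allylic alcohol.

**Step 7**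
Reactants: 9
Product: 10, methyl (Z)-7-oxohept-5-enoate
Conditions: Dess–Martin periodinane, NaHCO3, CH2Cl2, 0 °C; used immediately
Reagents that add atoms: none
Why: Buffered Dess–Martin oxidation gives the Z-enal without acid- or base-induced Z→E isomerisation.

**Step 8**
Reactants: 7; 10
Product: 11, methyl (5Z,7S)-7-hydroxy-7-[(1R,5S)-5-hydroxy-3-iodo-5-[(Z)-oct-2-en-1-yl]-2-oxocyclopent-3-en-1-yl]hept-5-enoate
Conditions: LDA (2.2 equiv), THF, −78 °C, 30 min; then 10 (1.3 equiv), −78 °C, 15 min; AcOH/THF quench at −78 °C; chromatography
Reagents that add atoms: none (both partners are numbered reactants)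
Why: Directed lithium aldol of the alkoxide/α′-enolate dianion. The ring-locked (E)-enolate reacts through a Zimmerman–Traxler chair to give the anti relationship (7S with 8R). The aldehyde should enter C8 on the face syn to the C12–OLi (lithium-bridged delivery) and anti to the bulkier octenyl CH2, which is also the thermodynamically preferred arrangement, setting 8R. Cold quench avoids retro-aldol and dehydration.

**Step 9**
Reactants: 11
Product: 12, 7-acetoxy-7,8-dihydroiodovulone I = methyl (5Z,7S)-7-acetoxy-7-[(1R,5S)-5-hydroxy-3-iodo-5-[(Z)-oct-2-en-1-yl]-2-oxocyclopent-3-en-1-yl]hept-5-enoate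
Conditions: Ac2O (3 equiv), pyridine, DMAP (5 mol %), CH2Cl2, −20 → 0 °C, quench at full conversion
Reagents that add atoms: acetic anhydride, CC(=O)OC(C)=O
Why: Nucleophile-catalysed acylation acetylates the secondary allylic C7–OH while the hindered tertiary C12–OH stays free; low temperature and short time suppress E1cB loss of acetate to the iodovulone dienone and C8 epimerisation.

## Compound list

1 | (Z)-oct-2-en-1-ol | CCCCC/C=C\CO | starting material
2 | (Z)-1-chlorooct-2-ene | CCCCC/C=C\CCl | intermediate
3 | (R)-4-(tert-butyldimethylsilyloxy)cyclopent-2-en-1-one | O=C1C=C[C@H](O[Si](C)(C)C(C)(C)C)C1 | starting material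
4 | (1S,4R)-4-(tert-butyldimethylsilyloxy)-1-[(Z)-oct-2-en-1-yl]cyclopent-2-en-1-ol | CCCCC/C=C\C[C@@]1(O)C=C[C@H](O[Si](C)(C)C(C)(C)C)C1 | intermediate
5 | (1S,4R)-1-[(Z)-oct-2-en-1-yl]cyclopent-2-ene-1,4-diol | CCCCC/C=C\C[C@@]1(O)C=C[C@H](O)C1 | intermediate
6 | (S)-4-hydroxy-4-[(Z)-oct-2-en-1-yl]cyclopent-2-en-1-one | CCCCC/C=C\C[C@@]1(O)C=CC(=O)C1 | intermediate
7 | (S)-4-hydroxy-2-iodo-4-[(Z)-oct-2-en-1-yl]cyclopent-2-en-1-one | CCCCC/C=C\C[C@@]1(O)C=C(I)C(=O)C1 | intermediate
8 | methyl 7-hydroxyhept-5-ynoate | COC(=O)CCCC#CCO | starting material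
9 | methyl (Z)-7-hydroxyhept-5-enoate | COC(=O)CCC/C=C\CO | intermediate
10 | methyl (Z)-7-oxohept-5-enoate | COC(=O)CCC/C=C\C=O | intermediate
11 | methyl (5Z,7S)-7-hydroxy-7-[(1R,5S)-5-hydroxy-3-iodo-5-[(Z)-oct-2-en-1-yl]-2-oxocyclopent-3-en-1-yl]hept-5-enoate | CCCCC/C=C\C[C@@]1(O)C=C(I)C(=O)[C@@H]1[C@H](/C=C\CCCC(=O)OC)O | intermediate
12 | 7-acetoxy-7,8-dihydroiodovulone I (7S,8R,12S) | CCCCC/C=C\C[C@@]1(O)C=C(I)C(=O)[C@@H]1[C@H](/C=C\CCCC(=O)OC)OC(C)=O | target

## Totals

Total steps: 9. Longest linear sequence: 7 (steps 1, 2, 3, 4, 5, 8, 9); the enal branch is 2 steps (6, 7).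

## Three steps most likely to fail

1. **Step 8 (dianion aldol).** The iodo-dienolate may be unstable, and the C8 facial and C7 anti/syn selectivities of a cyclopentenone lithium enolate with an enal may be modest, so expect a diastereomer mixture needing separation. Fallback: protect C12–OH as the TMS ether, convert to the 2-silyloxydiene (TMSOTf, Et3N) and run a Lewis-acid Mukaiyama aldol (BF3·OEt2, −78 °C) with 10; then acetylate and remove the silyl group with HF·pyridine. This uses a neutral silyl enol ether and an open transition state instead of a lithium dianion.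

2. **Step 2 (allylbarium addition).** Risks are γ-attack, Z→E leakage, and enolisation or elimination of the base-sensitive silyloxy-enone. Fallback: build the chain through an alkyne. Add propargylmagnesium bromide to 3 (clean SE2′ to the homopropargyl carbinol, anti to OTBS), alkylate the alkoxide/acetylide dianion with 1-iodopentane (n-BuLi, THF/DMPU), then Lindlar-reduce to the Z-olefin before steps 3–5.

3. **Step 5 (α-iodination).** The free homoallylic tertiary alcohol and Z-alkene could undergo 5-endo iodoetherification. Fallback: cap C12–OH as the TMS ether before iodination, carry the silyl ether through a mono-enolate aldol (LDA, 1.1 equiv) and acetylation, and remove it last with HF·pyridine. This changes the protecting-group strategy and the enolate type for the endgame.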